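**Retrosynthetic overview**
1. Ring C is cut at O1–C2 back to a 2',4',6'-trihydroxychalcone, and ring A is cut by a retro-Claisen to an open-chain cinnamoyl triketide stored as a 6-(cinnamoylmethyl)-4-hydroxy-2-pyrone. In the forward sense ring A and then ring C form in one flask as the last step, with C2 set by chalcone isomerase.
2. The acyl pyrone comes from the dianion of triacetic acid lactone and a Weinreb cinnamamide.
3. The threo (1R,2R) arylglycerol aryl ether comes from an Evans syn-aldol of an aryloxyacetyl oxazolidinone with 4-silyloxybenzaldehyde, followed by reductive removal of the auxiliary.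
4. The aryloxyacetyl imide comes from syringaldehyde by O-alkylation and Wittig olefination. Ring B and the hydroxyphenyl ring are bought; the pyrone ring is sacrificial.

Assumption: recombinant chalcone isomerase (EC 5.5.1.6, Medicago sativa enzyme) is treated as an obtainable catalyst, not as a starting material.

**Route**

Step 1
Reactants: 1 syringaldehyde (4-hydroxy-3,5-dimethoxybenzaldehyde); 2 (4S)-4-benzyl-3-(chloroacetyl)-1,3-oxazolidin-2-one
Product: 3 (4S)-4-benzyl-3-[(4-formyl-2,6-dimethoxyphenoxy)acetyl]-1,3-oxazolidin-2-one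
Conditions: K2CO3, DMF, 40 °C
Reagents that add atoms: none
Why: Williamson etherification, in which the weakly basic phenoxide of 1 displaces the activated α-chloride of 2 by SN2 faster than it attacks the imide carbonyl; the (4S) centre of the auxiliary is not touched.

Step 2
Reactants: 3 (4S)-4-benzyl-3-[(4-formyl-2,6-dimethoxyphenoxy)acetyl]-1,3-oxazolidin-2-one; 4 N-methoxy-N-methyl-2-(triphenyl-λ5-phosphanylidene)acetamide
Product: 5 (2E)-3-(4-{2-[(4S)-4-benzyl-2-oxo-1,3-oxazolidin-3-yl]-2-oxoethoxy}-3,5-dimethoxyphenyl)-N-methoxy-N-methylprop-2-enamide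
Conditions: toluene, 90 °C
Reagents that add atoms: none
Why: Wittig olefination with a carbonyl-stabilised ylide gives the (E)-alkene, and the resulting Weinreb enamide both removes the aldehyde before the aldol step and later serves as a mono-acylating group.

Step 3
Reactants: 5 (2E)-3-(4-{2-[(4S)-4-benzyl-2-oxo-1,3-oxazolidin-3-yl]-2-oxoethoxy}-3,5-dimethoxyphenyl)-N-methoxy-N-methylprop-2-enamide; 6 4-{[tert-butyl(dimethyl)silyl]oxy}benzaldehyde
Product: 8 (4S)-4-benzyl-3-[(2S,3R)-3-(4-{[tert-butyl(dimethyl)silyl]oxy}phenyl)-3-hydroxy-2-(2,6-dimethoxy-4-{(1E)-3-[methoxy(methyl)amino]-3-oxoprop-1-en-1-yl}phenoxy)propanoyl]-1,3-oxazolidin-2-one, via boron enolate 7 (not isolated)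
Conditions: dibutylboron triflate (Bu2BOTf, 1.3 equiv), iPr2NEt, CH2Cl2, −78 to 0 °C; then 6, −78 to 0 °C; then pH 7 NaH2PO4/Na2HPO4 buffer, MeOH, 30% H2O2, 0 °C
Reagents that add atoms: none
Why: Evans syn-aldol reaction, in which the dibutylboron (Z)-enolate 7 reacts through a closed Zimmerman–Traxler chair with the aldehyde on the enolate face away from the benzyl group of the (4S) auxiliary, setting both new centres as (2S,3R), the syn (threo) pair required.

Step 4
Reactants: 8 the aldol adduct of step 3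
Product: 10 (2E)-3-[4-({(1R,2R)-1-(4-{[tert-butyl(dimethyl)silyl]oxy}phenyl)-1,3-dihydroxypropan-2-yl}oxy)-3,5-dimethoxyphenyl]-N-methoxy-N-methylprop-2-enamide, via aldehyde 9 (not isolated)
Conditions: NaBH4, THF/H2O (4:1), 0 to 25 °C
Reagents that add atoms: none
Why: reductive cleavage of the N-acyl oxazolidinone, in which hydride attacks the activated imide carbonyl and then the released aldehyde 9 while the Weinreb enamide and the aryl silyl ether stay intact; no bond to a stereocentre is broken, and the ether carbon is now labelled R only because the CIP priorities change.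

Step 5
Reactants: 10 the diol of step 4; 11 triacetic acid lactone (4-hydroxy-6-methyl-2H-pyran-2-one)
Product: 13 6-{(3E)-4-[4-({(1R,2R)-1-(4-{[tert-butyl(dimethyl)silyl]oxy}phenyl)-1,3-dihydroxypropan-2-yl}oxy)-3,5-dimethoxyphenyl]-2-oxobut-3-en-1-yl}-4-hydroxy-2H-pyran-2-one, via dilithiated pyrone 12 (not isolated)
Conditions: 11 (5 equiv), LiN(iPr)2 (10 equiv), THF, −78 to −20 °C; then 10, −78 to 0 °C; then AcOH
Reagents that add atoms: none
Why: γ-acylation of a β-dicarbonyl dianion by a Weinreb amide, in which the methyl carbanion of 12 adds 1,2 to the amide to give a chelated tetrahedral adduct that is inert to the two lithium alkoxides of 10 (these only consume two further equivalents of 12) and releases the ketone on acidic quench; no stereocentre is affected.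

Step 6
Reactants: 13 the cinnamoylmethyl pyrone of step 5
Product: 16 (2S)-2-[4-({(1R,2R)-1,3-dihydroxy-1-(4-hydroxyphenyl)propan-2-yl}oxy)-3,5-dimethoxyphenyl]-5,7-dihydroxy-2,3-dihydro-4H-chromen-4-one, via triketo ester 14 (not isolated), via chalcone 15 (not isolated)
Conditions: Mg(OMe)2 (10 equiv), MeOH, 65 °C, 8 h; then added at 0 °C to HEPES buffer (pH 7.5, held with aq. HCl, 10% MeOH v/v) containing chalcone isomerase (EC 5.5.1.6, recombinant Medicago sativa enzyme, 0.1 mol %), 25 °C, 1 h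
Reagents that add atoms: none
Why: Proposed new method: a biomimetic polyketide cascade in which methoxide opens the pyrone to the magnesium-chelated triketo ester 14, the chelate (ketones enolised and deactivated, ester still electrophilic) directs a C6-to-C1 Claisen cyclisation and aromatisation to ring A of chalcone 15 with loss of the aryl silyl group, and the 6'-hydroxyl then closes ring C by 6-endo oxa-Michael addition inside chalcone isomerase, which delivers the phenolate to the one enone face that gives (2S) far faster than the uncatalysed closure at pH 7.5; the closest known reaction types are the magnesium methoxide ring-opening/Claisen cyclisation of 6-(acylmethyl)-4-hydroxy-2-pyrones to acylphloroglucinols and the chalcone isomerase cyclisation of 2',4',6'-trihydroxychalcones to (2S)-flavanones, and the untested point is the large para substituent on ring B, which is expected to point out of the open end of the binding cleft.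

**Compound list**

1 | syringaldehyde (4-hydroxy-3,5-dimethoxybenzaldehyde) | COc1cc(C=O)cc(OC)c1O | starting material
2 | (4S)-4-benzyl-3-(chloroacetyl)-1,3-oxazolidin-2-one | O=C1OC[C@H](Cc2ccccc2)N1C(=O)CCl | starting material
3 | (4S)-4-benzyl-3-[(4-formyl-2,6-dimethoxyphenoxy)acetyl]-1,3-oxazolidin-2-one | COc1cc(C=O)cc(OC)c1OCC(=O)N1[C@@H](Cc2ccccc2)COC1=O | intermediate
4 | N-methoxy-N-methyl-2-(triphenyl-λ5-phosphanylidene)acetamide | CON(C)C(=O)C=P(c1ccccc1)(c1ccccc1)c1ccccc1 | starting material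
5 | (2E)-3-(4-{2-[(4S)-4-benzyl-2-oxo-1,3-oxazolidin-3-yl]-2-oxoethoxy}-3,5-dimethoxyphenyl)-N-methoxy-N-methylprop-2-enamide | COc1cc(/C=C/C(=O)N(C)OC)cc(OC)c1OCC(=O)N1[C@@H](Cc2ccccc2)COC1=O | intermediate
6 | 4-{[tert-butyl(dimethyl)silyl]oxy}benzaldehyde | CC(C)(C)[Si](C)(C)Oc1ccc(C=O)cc1 | starting material
7 | dibutylboron (Z)-enolate of 5: (4S)-4-benzyl-3-[(Z)-1-[(dibutylboranyl)oxy]-2-(2,6-dimethoxy-4-{(1E)-3-[methoxy(methyl)amino]-3-oxoprop-1-en-1-yl}phenoxy)ethenyl]-1,3-oxazolidin-2-one | CCCCB(CCCC)O/C(=C\Oc1c(OC)cc(/C=C/C(=O)N(C)OC)cc1OC)N1[C@@H](Cc2ccccc2)COC1=O | intermediate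
8 | (4S)-4-benzyl-3-[(2S,3R)-3-(4-{[tert-butyl(dimethyl)silyl]oxy}phenyl)-3-hydroxy-2-(2,6-dimethoxy-4-{(1E)-3-[methoxy(methyl)amino]-3-oxoprop-1-en-1-yl}phenoxy)propanoyl]-1,3-oxazolidin-2-one | COc1cc(/C=C/C(=O)N(C)OC)cc(OC)c1O[C@H](C(=O)N1[C@@H](Cc2ccccc2)COC1=O)[C@H](O)c1ccc(O[Si](C)(C)C(C)(C)C)cc1 | intermediate
9 | (2S,3R)-3-(4-{[tert-butyl(dimethyl)silyl]oxy}phenyl)-3-hydroxy-2-(2,6-dimethoxy-4-{(1E)-3-[methoxy(methyl)amino]-3-oxoprop-1-en-1-yl}phenoxy)propanal | COc1cc(/C=C/C(=O)N(C)OC)cc(OC)c1O[C@H](C=O)[C@H](O)c1ccc(O[Si](C)(C)C(C)(C)C)cc1 | intermediate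
10 | (2E)-3-[4-({(1R,2R)-1-(4-{[tert-butyl(dimethyl)silyl]oxy}phenyl)-1,3-dihydroxypropan-2-yl}oxy)-3,5-dimethoxyphenyl]-N-methoxy-N-methylprop-2-enamide | COc1cc(/C=C/C(=O)N(C)OC)cc(OC)c1O[C@H](CO)[C@H](O)c1ccc(O[Si](C)(C)C(C)(C)C)cc1 | intermediate
11 | triacetic acid lactone (4-hydroxy-6-methyl-2H-pyran-2-one) | Cc1cc(O)cc(=O)o1 | starting material
12 | dilithium salt of 11, deprotonated at the 4-hydroxyl and at the 6-methyl group | [Li+].[Li+].[CH2-]c1cc([O-])cc(=O)o1 | intermediate
13 | 6-{(3E)-4-[4-({(1R,2R)-1-(4-{[tert-butyl(dimethyl)silyl]oxy}phenyl)-1,3-dihydroxypropan-2-yl}oxy)-3,5-dimethoxyphenyl]-2-oxobut-3-en-1-yl}-4-hydroxy-2H-pyran-2-one | COc1cc(/C=C/C(=O)Cc2cc(O)cc(=O)o2)cc(OC)c1O[C@H](CO)[C@H](O)c1ccc(O[Si](C)(C)C(C)(C)C)cc1 | intermediate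
14 | methyl (8E)-9-[4-({(1R,2R)-1-(4-{[tert-butyl(dimethyl)silyl]oxy}phenyl)-1,3-dihydroxypropan-2-yl}oxy)-3,5-dimethoxyphenyl]-3,5,7-trioxonon-8-enoate | COC(=O)CC(=O)CC(=O)CC(=O)/C=C/c1cc(OC)c(O[C@H](CO)[C@H](O)c2ccc(O[Si](C)(C)C(C)(C)C)cc2)c(OC)c1 | intermediate
15 | (2E)-3-[4-({(1R,2R)-1,3-dihydroxy-1-(4-hydroxyphenyl)propan-2-yl}oxy)-3,5-dimethoxyphenyl]-1-(2,4,6-trihydroxyphenyl)prop-2-en-1-one | COc1cc(/C=C/C(=O)c2c(O)cc(O)cc2O)cc(OC)c1O[C@H](CO)[C@H](O)c1ccc(O)cc1 | intermediate
16 | (2S)-2-[4-({(1R,2R)-1,3-dihydroxy-1-(4-hydroxyphenyl)propan-2-yl}oxy)-3,5-dimethoxyphenyl]-5,7-dihydroxy-2,3-dihydro-4H-chromen-4-one | COc1cc([C@@H]2CC(=O)c3c(O)cc(O)cc3O2)cc(OC)c1O[C@H](CO)[C@H](O)c1ccc(O)cc1 | target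

**Step count and risks**

Total step count: 6. Longest linear sequence: 6 steps (1 → 3 → 5 → 8 → 10 → 13 → 16).

Steps most likely to fail:

Step 6 (most risky). The triketo ester can also close by the aldol mode (to a stilbene-type resorcylate) or by a carbon Michael addition, and the enzyme may not accept a chalcone with so large a ring B substituent. Fallback: set out from pyrone 13, run the Mg(OMe)2 stage alone and let chalcone 15 close without the enzyme in NaHCO3 buffer (pH 8.5)/MeOH at 25 °C. This gives target 16 together with its C2 epimer, the (2R)-flavanone F1. The two are diastereomers and are separated by preparative reverse-phase HPLC. F1 is reopened to chalcone 15 with cold 2 M KOH and sent through the closure again, so the material comes back to the route at 16 by separation and recycling instead of catalyst control.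

Step 5. The dilithium alkoxide of 10 may be poorly soluble or the acylation may stall. Fallback: set out from diol 10 and close the 1,3-diol with 2,2-dimethoxypropane and pyridinium 4-toluenesulfonate in acetone at 25 °C to the acetonide F2. Acylate dilithiated 11 with F2 (now only 2.5 equiv of dianion) to the acetonide pyrone F3. Remove the acetonide with 80% aq. AcOH at 40 °C, which leaves the aryl silyl ether in place and comes back to the route at 13.

Step 1. The phenoxide may attack the imide carbonyl of 2, or the base may degrade the α-halo imide. Fallback: set out from 1 and alkylate it with tert-butyl bromoacetate (K2CO3, acetone, 56 °C) to tert-butyl (4-formyl-2,6-dimethoxyphenoxy)acetate F4. Cleave the ester with CF3CO2H in CH2Cl2 to (4-formyl-2,6-dimethoxyphenoxy)acetic acid F5. Convert F5 with pivaloyl chloride and Et3N in THF at −20 °C into its pivalic mixed anhydride F6, and acylate (4S)-4-benzyl-1,3-oxazolidin-2-one with F6 in the presence of LiCl at 25 °C, which comes back to the route at 3.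

**Further compounds**

F1 | step 6 | (2R)-2-[4-({(1R,2R)-1,3-dihydroxy-1-(4-hydroxyphenyl)propan-2-yl}oxy)-3,5-dimethoxyphenyl]-5,7-dihydroxy-2,3-dihydro-4H-chromen-4-one | COc1cc([C@H]2CC(=O)c3c(O)cc(O)cc3O2)cc(OC)c1O[C@H](CO)[C@H](O)c1ccc(O)cc1
F2 | step 5 | (2E)-3-[4-({(4R,5R)-4-(4-{[tert-butyl(dimethyl)silyl]oxy}phenyl)-2,2-dimethyl-1,3-dioxan-5-yl}oxy)-3,5-dimethoxyphenyl]-N-methoxy-N-methylprop-2-enamide | COc1cc(/C=C/C(=O)N(C)OC)cc(OC)c1O[C@@H]1COC(C)(C)O[C@@H]1c1ccc(O[Si](C)(C)C(C)(C)C)cc1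
F3 | step 5 | 6-{(3E)-4-[4-({(4R,5R)-4-(4-{[tert-butyl(dimethyl)silyl]oxy}phenyl)-2,2-dimethyl-1,3-dioxan-5-yl}oxy)-3,5-dimethoxyphenyl]-2-oxobut-3-en-1-yl}-4-hydroxy-2H-pyran-2-one | COc1cc(/C=C/C(=O)Cc2cc(O)cc(=O)o2)cc(OC)c1O[C@@H]1COC(C)(C)O[C@@H]1c1ccc(O[Si](C)(C)C(C)(C)C)cc1
F4 | step 1 | tert-butyl (4-formyl-2,6-dimethoxyphenoxy)acetate | COc1cc(C=O)cc(OC)c1OCC(=O)OC(C)(C)C
F5 | step 1 | (4-formyl-2,6-dimethoxyphenoxy)acetic acid | COc1cc(C=O)cc(OC)c1OCC(=O)O
F6 | step 1 | (4-formyl-2,6-dimethoxyphenoxy)acetic 2,2-dimethylpropanoic anhydride | COc1cc(C=O)cc(OC)c1OCC(=O)OC(=O)C(C)(C)C
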